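**Assumption:** lactone alcohol 1 (two steps from L‑glutamic acid, commercially available) is taken as a cheap commercial chiral starting material, and the target is taken as drawn, i.e. the 2,5‑trans oxolane (2R,5S).

## Retrosynthetic overview

1. C(sp)–C(sp2) disconnection of the enyne: terminal alkyne 9 plus (1E,9E)-1,10-dibromodeca-1,9-diene 11 (from deca-1,9-diyne), joined last by mono-Sonogashira coupling.
2. The oxolane (the only ring) and the ester chain come from one light-driven cobalt/photoredox cyclization–Giese cascade of alkenynol 7 with methyl acrylate, which forms the ring C–O bond and the CH2–CH2 bond of the chain and sets the chain-bearing carbon trans to the alkyne-bearing carbon.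
3. Alkenynol 7 comes from lactone 1: CH2OH → C≡CH (oxidation, Seyferth–Gilbert), then lactone → lactol → methylenation.
4. The alkyne-bearing stereocentre is bought in 1 and its C–O bond is never broken; the second stereocentre is set by it in the cascade.

## Route

**Step 1**
Reactants: 1, (S)-5-(hydroxymethyl)dihydrofuran-2(3H)-one
Product: 2, (S)-5-oxotetrahydrofuran-2-carbaldehyde
Conditions: Dess–Martin periodinane, NaHCO3, CH2Cl2, 0 °C → rt; filter, use crude at once
Reagents that add atoms: none
Why: Dess–Martin oxidation of the primary alcohol under neutral, non-epimerizing conditions; the lactone and the stereocentre are untouched.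

**Step 2**
Reactants: 2, (S)-5-oxotetrahydrofuran-2-carbaldehyde; 3, dimethyl (1-diazo-2-oxopropyl)phosphonate
Product: 4, (S)-5-ethynyldihydrofuran-2(3H)-one
Conditions: 3, NaOMe, THF, −78 °C (pre-forms the diazomethylphosphonate anion); then 2, −78 → 0 °C; AcOH quench
Reagents that add atoms: Ohira–Bestmann reagent 3, CC(=O)C(=[N+]=[N-])P(=O)(OC)OC (supplies the terminal alkyne carbon)
Why: Seyferth–Gilbert homologation (Ohira–Bestmann reagent) turns the aldehyde into the terminal alkyne; the aprotic, low-temperature variant limits lactone opening and α-epimerization, and the stereocentre becomes a robust propargylic centre.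

**Step 3**
Reactants: 4, (S)-5-ethynyldihydrofuran-2(3H)-one
Product: 5, (5S)-5-ethynyltetrahydrofuran-2-ol (anomer mixture)
Conditions: DIBAL-H (1.1 equiv), CH2Cl2, −78 °C; Rochelle salt work-up
Reagents that add atoms: none
Why: Partial DIBAL reduction of a γ-lactone stops at the lactol at −78 °C; the alkyne and the stereocentre are not affected.

**Step 4**
Reactants: 5, (5S)-5-ethynyltetrahydrofuran-2-ol; 6, methyltriphenylphosphonium bromide
Product: 7, (S)-hept-6-en-1-yn-3-ol
Conditions: 6 (3.5 equiv), KOtBu (3.3 equiv), THF, 0 °C → rt; isolate carefully (volatile)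
Reagents that add atoms: methyltriphenylphosphonium bromide 6, C[P+](c1ccccc1)(c1ccccc1)c1ccccc1.[Br-] (supplies the =CH2 carbon)
Why: Wittig methylenation of the open hydroxy-aldehyde form of the lactol releases the secondary alcohol; excess ylide covers the OH and alkyne C–H, and the carbinol C–O bond is not broken, so configuration is retained.

**Step 5 (key step)**
Reactants: 7, (S)-hept-6-en-1-yn-3-ol; 8, methyl acrylate
Product: 9, methyl 4-[(2R,5S)-5-ethynyltetrahydrofuran-2-yl]butanoate (2,5-trans)
Conditions: bis(4,4,4-trifluoro-1-phenylbutane-1,3-dionato)cobalt(II) (10 mol%), 4CzIPN (2 mol%), 2,4,6-collidine (20 mol%), 8 (4 equiv), PhCF3 (0.05 M), 450 nm LEDs, 25 °C, Ar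
Reagents that add atoms: methyl acrylate 8, C=CC(=O)OC
Why: Proposed new method: a redox-neutral cobalt/photoredox alkenol carboetherification. Excited 4CzIPN (E* ≈ +1.35 V) oxidises the Co(II)–alkenol adduct, with collidine taking the proton, to a diketonato-Co(III) alkoxide; this delivers oxygen 5-exo to the pendant alkene inside the cobalt coordination sphere (ring C–O bond, Co(II) released) through a chair-like transition state with the ethynyl group pseudo-equatorial, giving the 2,5-trans (tetrahydrofuran-2-yl)methyl radical; the primary radical adds to methyl acrylate (new C–C bond) and the α-ester radical (≈ −0.6 V) is reduced by 4CzIPN•− (≈ −1.2 V) and protonated by collidinium, closing both cycles without O2 or a stoichiometric H-donor, the two species that divert this radical in the thermal process. The closest known reaction types are the thermal cobalt(II)-diketonate aerobic oxidative cyclization of 1-substituted pent-4-en-1-ols (2,5-trans, typically ≥95:5 for alkyl and aryl substituents, with the carbon radical interceptable by acceptor alkenes under O2/cyclohexadiene) and photoredox Giese additions closed by reductive radical-polar crossover. The new stereocentre is set only by the bought one (all catalysts achiral); I expect trans:cis of roughly 10:1 or better because ethynyl is a slim substituent, with the cis isomer removed by chromatography.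

**Step 6**
Reactants: 10, deca-1,9-diyne
Product: 11, (1E,9E)-1,10-dibromodeca-1,9-diene
Conditions: Cp2Zr(H)Cl (2.3 equiv), CH2Cl2, rt; then NBS (2.3 equiv), 0 °C
Reagents that add atoms: N-bromosuccinimide, BrN1C(=O)CCC1=O
Why: Double hydrozirconation (syn, terminal Zr) followed by bromodezirconation with retention gives the (E)-1-bromoalkene at both ends.

**Step 7**
Reactants: 9, methyl 4-[(2R,5S)-5-ethynyltetrahydrofuran-2-yl]butanoate; 11, (1E,9E)-1,10-dibromodeca-1,9-diene (4 equiv, excess recovered)
Product: 12, mutafuran C, methyl 4-[(2R,5S)-5-[(3E,11E)-12-bromododeca-3,11-dien-1-yn-1-yl]tetrahydrofuran-2-yl]butanoate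
Conditions: Pd(PPh3)2Cl2 (5 mol%), CuI (10 mol%), i-Pr2NH, THF (degassed), rt
Reagents that add atoms: dibromodiene 11, Br/C=C/CCCCCC/C=C/Br
Why: Sonogashira coupling of the terminal alkyne with one alkenyl bromide proceeds with retention of the E geometry; the excess of the symmetric dibromide enforces mono-coupling and leaves the second (E)-vinyl bromide as the natural-product terminus, while the ester and both stereocentres are inert.

## Compound list

1 | (S)-5-(hydroxymethyl)dihydrofuran-2(3H)-one | O=C1CC[C@@H](CO)O1 | starting material
2 | (S)-5-oxotetrahydrofuran-2-carbaldehyde | O=C1CC[C@@H](C=O)O1 | intermediate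
3 | dimethyl (1-diazo-2-oxopropyl)phosphonate | CC(=O)C(=[N+]=[N-])P(=O)(OC)OC | starting material
4 | (S)-5-ethynyldihydrofuran-2(3H)-one | O=C1CC[C@@H](C#C)O1 | intermediate
5 | (5S)-5-ethynyltetrahydrofuran-2-ol | OC1CC[C@@H](C#C)O1 | intermediate
6 | methyltriphenylphosphonium bromide | C[P+](c1ccccc1)(c1ccccc1)c1ccccc1.[Br-] | starting material
7 | (S)-hept-6-en-1-yn-3-ol | C=CCC[C@@H](C#C)O | intermediate
8 | methyl acrylate | C=CC(=O)OC | starting material
9 | methyl 4-[(2R,5S)-5-ethynyltetrahydrofuran-2-yl]butanoate | COC(=O)CCC[C@@H]1CC[C@@H](C#C)O1 | intermediate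
10 | deca-1,9-diyne | C#CCCCCCCC#C | starting material
11 | (1E,9E)-1,10-dibromodeca-1,9-diene | Br/C=C/CCCCCC/C=C/Br | intermediate
12 | mutafuran C | COC(=O)CCC[C@@H]1CC[C@@H](C#C/C=C/CCCCCC/C=C/Br)O1 | target

## Summary

Total steps: 7. Longest linear sequence: 6 (1 → 2 → 4 → 5 → 7 → 9 → 12).

Steps most likely to fail:

1. **Step 5 (proposed new cascade).** The photogenerated Co(III) alkoxide may not cyclize, or may leak free alkoxyl radicals and give lower trans selectivity; acrylate telomers are also possible. Fallback with known chemistry, stepwise: aerobic cobalt(II)-catalysed oxidative cyclization of 7 (Co(modp)2, O2, t-BuOOH, i-PrOH, 55 °C) to trans-[(2S,5S)-5-ethynyltetrahydrofuran-2-yl]methanol, then I2/PPh3/imidazole to the iodide, then tin- or silane-mediated Giese addition to methyl acrylate to reach 9.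

2. **Step 2 (homologation of the α-acyloxy aldehyde).** Aldehyde 2 can epimerize, hydrate or suffer lactone opening. Fallback: install the alkyne after ring formation. Protect 1 as its TBDPS ether, reduce with DIBAL and methylenate to (S)-1-(silyloxy)hex-5-en-2-ol, cyclize with acrylate, desilylate, oxidize, and run the Ohira–Bestmann reaction on the more robust oxolane-2-carbaldehyde before the Sonogashira coupling.

3. **Step 7 (statistical mono-Sonogashira).** Bis-coupling, Glaser dimer or difficult separation from excess 11 could erode yield. Fallback: couple 9 with the singly reactive (E)-9-iodonon-8-enal (from non-8-yn-1-ol by hydrozirconation/iodination and oxidation), then install the terminal (E)-vinyl bromide by Takai olefination (CHBr3, CrCl2).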